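Plot L against time and take the area under the curve: the meeting on this flask resolved on that, and the blackboard shows why.

all flasks: L 34 mM
- teal: G 5.9 mol%; run made earlier
- violet: G 25 mol%; run made earlier
- eta: G 10 mol%; time 4.0 min
- epsilon: G 30 mol%; time 4.0 min

| run | time / min | Q / % | L / % |
|---|---|---|---|
| teal | 0.500 | 4 | 90 |
| teal | 1.33 | 19 | 61 |
| teal | 2.50 | 44 | 31 |
| teal | 4.00 | 55 | 12 |
| violet | 0.500 | 10 | 84 |
| violet | 1.33 | 55 | 31 |
| violet | 2.50 | 76 | 3 |
| violet | 4.00 | 78 | 1 |

(scatter of a reading: 1.5 percentage points)

- the average divides the monomer in chains by the number of chains begun, living and dead together
- what was read earlier has a scatter of 1.5 percentage points, one standard deviation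
- the earlier runs do not show the number of chains; that part of a forecast is a guess

- which of the two ends with the longer chains by the average number of monomer units in a chain (chains begun, living or dead) ("neither" if they lie within 10 %) (eta / epsilon / neither)
- average number of monomer units in a chain (chains begun, living or dead) at the end, eta
- average number of monomer units in a chain (chains begun, living or dead) at the end, epsilon

The chair opened with the difficulty: the length is Q, the monomer in chains, divided by the chains begun from the initiator G, and the readings show Q and the monomer L but no count of chains. The kineticist answered that the missing material offers a handle. She called the area under L, with L as a fraction of its charge, the exposure A, and her trapezoids gave 1.96 min for teal and 1.17 min for violet. She argued that a side path first order in L makes the part missing from L and Q proportional to A. That part read 33.0 % in teal and 21.0 % in violet, which gives 0.168 min⁻¹ and 0.179 min⁻¹. Their mean, 0.174 min⁻¹, is the side-loss constant k_s, a reading that puts the half-life of L by that path at 3.98 min. On that argument, dividing a flask's missing part by k_s returns its exposure.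

She added that exposure was smaller in violet than in teal, the run with more G. If starting a chain takes L, she reasoned, part of a heavy charge of G stays unbegun, so she expected lengths above Q over G, the more so at high G. The forecaster wrote, “I assume about 95% of G has started, possibly fewer if initiation needs L”, and the forecast gave eta the longer chains: 7 (6.2 to 8.3) for eta and 2.8 (2.5 to 3.5) for epsilon.

    L + D → J + Q (k = 0.790 M⁻¹ s⁻¹)
    L + J → Q + J, rate k2*[J]*[L] (k = 5.30 M⁻¹ s⁻¹)
    G → D (k = 0.0230 s⁻¹)
    L → E (k = 0.00290 s⁻¹)

The simulation gives eta the longer chains, 9.04 units against 5.35 in epsilon, and at 4.00 min the side product E, in percent of the L charged, stands at 27.7 % in eta and 17.6 % in epsilon, which divided by k_s gives exposures of 1.59 min and 1.01 min. At that time J, the living end with one for each chain begun, amounts to 75.5 % of the G charged in eta but 51.3 % in epsilon, where D, formed from G, stands at 4.93 mM. A neighbour of eta charged with 2.5 mol% of G holds E at 41.0 % of the L charged, an exposure of 2.36 min, and its J amounts to 90.5 % of its charge of G.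

All runs are calculated on assumed constants; scatter was added.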